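**Plan**

- The retrosynthesis cuts the pyranone ring (ring C) twice: at the aryl–oxygen bond O1–C8a and at C3–C4. O1–C8a lies on ring A ortho to the C4 carbonyl, so it can be made by addition–elimination at a carbon bearing one fluorine, placed between C4a and the side-chain carbon C8. With no second ortho leaving group, closure toward C6 cannot occur.
- The fragments are acid chloride 13 (ring A with C4 and the complete, protected C8 chain) and ketone 17 (ring B, C2, C3 and the 3-oxygen).
- Forward: rings A and B are bought. The chain is built on 2,4,6-trifluorophenylacetic acid (Weinreb amide, isopropenyl Grignard, reduction, silylation). C4 is added by ring lithiation, two fluorines are exchanged for allyloxy groups, and ring C, the only ring formed, closes in step 11.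
- The single stereocentre C2'' (S) comes from the CBS reduction of enone 5 with the (R)-oxazaborolidine and is carried on unchanged as its TBS ether.
- The end is acid (MOM and TBS off), then Pd(0) (both allyl ethers off).

Key step: step 11

Remark: locants C2–C8a refer to the chromen-4-one and C1''–C4'' to the side chain. Where two like groups react in one operation (steps 6, 12, 13), the intermediate named is the one expected from the faster site; the other order would lead to the same product.

**Route**

Step 1
Reactants: 1 2,4,6-trifluorophenylacetic acid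
Product: 3 N-methoxy-N-methyl-2-(2,4,6-trifluorophenyl)acetamide, via acyl imidazolide 2 (not isolated)
Conditions: CDI (1.1 equiv), THF, rt; then MeNH(OMe)·HCl (1.2 equiv), rt
Reagents that add atoms: N,O-dimethylhydroxylamine hydrochloride (CNOC.Cl)
Why: Amide coupling through the acyl imidazolide is routine for arylacetic acids and should give the Weinreb amide needed for a single Grignard addition.

Step 2
Reactants: 3 N-methoxy-N-methyl-2-(2,4,6-trifluorophenyl)acetamide
Product: 5 3-methyl-1-(2,4,6-trifluorophenyl)but-3-en-2-one, via magnesium chelate 4 (not isolated)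
Conditions: CH2=C(CH3)MgBr (1.5 equiv), THF, −20 → 0 °C; inverse quench into cold 1 M HCl
Reagents that add atoms: isopropenylmagnesium bromide (C=C(C)[Mg]Br)
Why: In this Weinreb ketone synthesis the five-membered magnesium chelate 4 should hold the tetrahedral adduct until the quench, so the Grignard reagent adds once only, and pouring into cold acid keeps the released amine protonated and away from the enone.

Step 3
Reactants: 5 3-methyl-1-(2,4,6-trifluorophenyl)but-3-en-2-one
Product: 6 (S)-3-methyl-1-(2,4,6-trifluorophenyl)but-3-en-2-ol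
Conditions: (R)-Me-CBS (0.2 equiv), catecholborane (1.5 equiv), toluene, −78 °C; aq. NaOH work-up
Reagents that add atoms: none
Why: In the Corey–Bakshi–Shibata reduction the α-branched alkenyl group should act as the large and the arylmethyl group as the small substituent, so the (R)-catalyst should deliver hydride to the face that gives the (S)-carbinol (mirror image of the (S)-catalyst/aryl methyl ketone case), and catecholborane at −78 °C should leave the C=C bond alone.

Step 4
Reactants: 6 (S)-3-methyl-1-(2,4,6-trifluorophenyl)but-3-en-2-ol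
Product: 7 (S)-tert-butyldimethyl{[3-methyl-1-(2,4,6-trifluorophenyl)but-3-en-2-yl]oxy}silane
Conditions: TBSCl, imidazole, DMF, rt
Reagents that add atoms: tert-butyldimethylsilyl chloride (CC(C)(C)[Si](C)(C)Cl)
Why: Silylation of the secondary alcohol proceeds at oxygen with retention at C2'' and should give an ether that withstands the organolithium, alkoxide, hydroxide and enolate steps ahead.

Step 5
Reactants: 7 (S)-tert-butyldimethyl{[3-methyl-1-(2,4,6-trifluorophenyl)but-3-en-2-yl]oxy}silane
Product: 9 allyl 2,4,6-trifluoro-3-[(S)-2-(tert-butyldimethylsilyloxy)-3-methylbut-3-enyl]benzoate, via aryllithium 8 (not isolated)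
Conditions: n-BuLi (1.05 equiv), THF, −78 °C; then cannulated into ClCO2CH2CH=CH2 (2 equiv), THF, −78 °C
Reagents that add atoms: allyl chloroformate (C=CCOC(=O)Cl)
Why: This is a directed ortho-lithiation followed by acylation with a chloroformate: the two ring hydrogens, each flanked by two fluorines, are the most acidic sites and are equivalent, the aryllithium is stable at −78 °C, and inverse addition to excess chloroformate should stop at the ester.

Step 6
Reactants: 9 allyl 2,4,6-trifluoro-3-[(S)-2-(tert-butyldimethylsilyloxy)-3-methylbut-3-enyl]benzoate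
Product: 11 allyl 4,6-bis(allyloxy)-2-fluoro-3-[(S)-2-(tert-butyldimethylsilyloxy)-3-methylbut-3-enyl]benzoate, via 6-allyloxy mono-ether 10 (not isolated)
Conditions: CH2=CHCH2OH (2.2 equiv), NaH (2.1 equiv), DMF, −10 °C → rt
Reagents that add atoms: allyl alcohol (C=CCO)
Why: In this twofold nucleophilic aromatic substitution the ester activates all three fluorines, but the one between the ester and the branched side chain is the most shielded, so the open ortho-fluorine and then the para-fluorine should react first, each alkoxy group entered lowers the reactivity of the ring, and the allyl ester is degenerate toward allyloxide.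

Step 7
Reactants: 11 allyl 4,6-bis(allyloxy)-2-fluoro-3-[(S)-2-(tert-butyldimethylsilyloxy)-3-methylbut-3-enyl]benzoate
Product: 12 4,6-bis(allyloxy)-2-fluoro-3-[(S)-2-(tert-butyldimethylsilyloxy)-3-methylbut-3-enyl]benzoic acid
Conditions: LiOH·H2O, THF–H2O, 50 °C; then 1 M HCl to pH 3, 0 °C
Reagents that add atoms: lithium hydroxide ([Li+].[OH-])
Why: Saponification of the ester should proceed without loss of the remaining fluorine, because the carboxylate formed deactivates the ring, and the silyl and allyl ethers are stable to aqueous hydroxide.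

Step 8
Reactants: 12 4,6-bis(allyloxy)-2-fluoro-3-[(S)-2-(tert-butyldimethylsilyloxy)-3-methylbut-3-enyl]benzoic acid
Product: 13 4,6-bis(allyloxy)-2-fluoro-3-[(S)-2-(tert-butyldimethylsilyloxy)-3-methylbut-3-enyl]benzoyl chloride
Conditions: Me2C=C(Cl)NMe2 (1.2 equiv), CH2Cl2, 0 °C → rt; evaporated and used crude
Reagents that add atoms: 1-chloro-N,N,2-trimethylprop-1-en-1-amine (CC(C)=C(Cl)N(C)C)
Why: Ghosez's chloroenamine forms acid chlorides under neutral conditions and releases only an amide, which should spare the TBS ether, the allyl ethers and the alkene.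

Step 9
Reactants: 14 2-bromo-1-(4-methoxyphenyl)ethanone
Product: 16 2-hydroxy-1-(4-methoxyphenyl)ethanone, via formate ester 15 (not isolated)
Conditions: HCO2Na, EtOH–H2O, reflux
Reagents that add atoms: sodium formate ([Na+].[O-]C=O)
Why: SN2 displacement of the phenacyl bromide by formate and hydrolysis of the formate ester in the same pot is a standard entry to α-hydroxy ketones.

Step 10
Reactants: 16 2-hydroxy-1-(4-methoxyphenyl)ethanone
Product: 17 2-(methoxymethoxy)-1-(4-methoxyphenyl)ethanone
Conditions: MOMCl, i-Pr2NEt, CH2Cl2, 0 °C → rt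
Reagents that add atoms: chloromethyl methyl ether (COCCl)
Why: O-Alkylation of the primary alcohol with MOMCl and Hünig's base (acetal formation) masks the future 3-OH as an ether that is stable to amide bases.

Step 11
Reactants: 13 4,6-bis(allyloxy)-2-fluoro-3-[(S)-2-(tert-butyldimethylsilyloxy)-3-methylbut-3-enyl]benzoyl chloride; 17 2-(methoxymethoxy)-1-(4-methoxyphenyl)ethanone
Product: 19 5,7-bis(allyloxy)-8-[(S)-2-(tert-butyldimethylsilyloxy)-3-methylbut-3-enyl]-3-(methoxymethoxy)-2-(4-methoxyphenyl)chromen-4-one, via 2-alkoxy-1,3-diketone 18 (not isolated)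
Conditions: 17 (2.2 equiv), LiHMDS (2.2 equiv), THF, −78 °C; 13 (1.0 equiv), −78 → 0 °C; then DMF, THF distilled off, 70 °C
Reagents that add atoms: none
Why: The lithium enolate of 17, kept in excess, is acylated at carbon by 13 (C3–C4 bond) and the 2-alkoxy-1,3-diketone 18 is deprotonated at once by the second equivalent, any enol ester from O-acylation being an acyl donor that the excess enolate should convert into the same diketonate. On warming in DMF the enolate oxygen on the anisoyl carbon adds to the fluorine-bearing ring carbon, the Meisenheimer anion is stabilised by the C4 carbonyl, and loss of fluoride as inert LiF forms O1–C8a without touching the TBS ether. The closest known reaction type is the synthesis of chromones, flavones and 4-quinolones from 2-halobenzoyl chlorides by C-acylation of an enolate or enamine followed by intramolecular SNAr. The six-membered pyranone closes by addition–elimination at an aromatic sp2 carbon, which, counted on the C8a=C4a bond that passes the charge to the carbonyl, is a 6-endo-trig closure (an intramolecular oxa-Michael addition with β-elimination). No stereocentre is formed and C2'' is not involved. The step needs C- over O-acylation, secured by the excess chelated lithium enolate, and a single site of closure, secured by the substrate, which carries one fluorine only, placed between C4a and the chain-bearing carbon and meta to both allyloxy groups so that it stays electrophilic.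

Step 12
Reactants: 19 5,7-bis(allyloxy)-8-[(S)-2-(tert-butyldimethylsilyloxy)-3-methylbut-3-enyl]-3-(methoxymethoxy)-2-(4-methoxyphenyl)chromen-4-one
Product: 21 5,7-bis(allyloxy)-3-hydroxy-8-[(S)-2-hydroxy-3-methylbut-3-enyl]-2-(4-methoxyphenyl)chromen-4-one, via 3-hydroxy silyl ether 20 (not isolated)
Conditions: HCl (ca. 1 M) in MeOH–THF, rt → 35 °C
Reagents that add atoms: none
Why: Acid-catalysed methanolysis should cleave the enol-type MOM acetal and the silyl ether in one operation, while the aryl allyl ethers, the 4'-methyl ether and the isopropenyl carbinol are inert to dilute methanolic HCl and C2'' is not ionised.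

Step 13
Reactants: 21 5,7-bis(allyloxy)-3-hydroxy-8-[(S)-2-hydroxy-3-methylbut-3-enyl]-2-(4-methoxyphenyl)chromen-4-one
Product: 23 3,5,7-trihydroxy-8-[(S)-2-hydroxy-3-methylbut-3-enyl]-2-(4-methoxyphenyl)chromen-4-one, via 5-O-allyl ether 22 (not isolated)
Conditions: Pd(PPh3)4 (5 mol%), morpholine (10 equiv), THF, rt, argon
Reagents that add atoms: none
Why: In this Tsuji–Trost deallylation Pd(0) ionises the aryl allyl ethers to π-allyl complexes that morpholine traps, whereas the free secondary allylic alcohol is not a leaving group, so both phenols should be released under nearly neutral conditions to give the target.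

**Compound list**

1 | 2,4,6-trifluorophenylacetic acid | OC(=O)Cc1c(F)cc(F)cc1F | starting material
2 | 1-[(2,4,6-trifluorophenyl)acetyl]imidazole | O=C(Cc1c(F)cc(F)cc1F)n1ccnc1 | intermediate (not isolated)
3 | N-methoxy-N-methyl-2-(2,4,6-trifluorophenyl)acetamide | CON(C)C(=O)Cc1c(F)cc(F)cc1F | intermediate
4 | bromomagnesium 2-[methoxy(methyl)amino]-3-methyl-1-(2,4,6-trifluorophenyl)but-3-en-2-olate (chelated tetrahedral adduct) | C=C(C)C(O[Mg]Br)(Cc1c(F)cc(F)cc1F)N(C)OC | intermediate (not isolated)
5 | 3-methyl-1-(2,4,6-trifluorophenyl)but-3-en-2-one | C=C(C)C(=O)Cc1c(F)cc(F)cc1F | intermediate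
6 | (S)-3-methyl-1-(2,4,6-trifluorophenyl)but-3-en-2-ol | C=C(C)[C@@H](O)Cc1c(F)cc(F)cc1F | intermediate
7 | (S)-tert-butyldimethyl{[3-methyl-1-(2,4,6-trifluorophenyl)but-3-en-2-yl]oxy}silane | C=C(C)[C@@H](O[Si](C)(C)C(C)(C)C)Cc1c(F)cc(F)cc1F | intermediate
8 | {3-[(S)-2-(tert-butyldimethylsilyloxy)-3-methylbut-3-enyl]-2,4,6-trifluorophenyl}lithium | C=C(C)[C@@H](O[Si](C)(C)C(C)(C)C)Cc1c(F)cc(F)c([Li])c1F | intermediate (not isolated)
9 | allyl 2,4,6-trifluoro-3-[(S)-2-(tert-butyldimethylsilyloxy)-3-methylbut-3-enyl]benzoate | C=C(C)[C@@H](O[Si](C)(C)C(C)(C)C)Cc1c(F)cc(F)c(C(=O)OCC=C)c1F | intermediate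
10 | allyl 6-(allyloxy)-2,4-difluoro-3-[(S)-2-(tert-butyldimethylsilyloxy)-3-methylbut-3-enyl]benzoate | C=C(C)[C@@H](O[Si](C)(C)C(C)(C)C)Cc1c(F)cc(OCC=C)c(C(=O)OCC=C)c1F | intermediate (not isolated)
11 | allyl 4,6-bis(allyloxy)-2-fluoro-3-[(S)-2-(tert-butyldimethylsilyloxy)-3-methylbut-3-enyl]benzoate | C=C(C)[C@@H](O[Si](C)(C)C(C)(C)C)Cc1c(OCC=C)cc(OCC=C)c(C(=O)OCC=C)c1F | intermediate
12 | 4,6-bis(allyloxy)-2-fluoro-3-[(S)-2-(tert-butyldimethylsilyloxy)-3-methylbut-3-enyl]benzoic acid | C=C(C)[C@@H](O[Si](C)(C)C(C)(C)C)Cc1c(OCC=C)cc(OCC=C)c(C(=O)O)c1F | intermediate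
13 | 4,6-bis(allyloxy)-2-fluoro-3-[(S)-2-(tert-butyldimethylsilyloxy)-3-methylbut-3-enyl]benzoyl chloride | C=C(C)[C@@H](O[Si](C)(C)C(C)(C)C)Cc1c(OCC=C)cc(OCC=C)c(C(=O)Cl)c1F | intermediate
14 | 2-bromo-1-(4-methoxyphenyl)ethanone | COc1ccc(C(=O)CBr)cc1 | starting material
15 | 2-(4-methoxyphenyl)-2-oxoethyl formate | COc1ccc(C(=O)COC=O)cc1 | intermediate (not isolated)
16 | 2-hydroxy-1-(4-methoxyphenyl)ethanone | COc1ccc(C(=O)CO)cc1 | intermediate
17 | 2-(methoxymethoxy)-1-(4-methoxyphenyl)ethanone | COCOCC(=O)c1ccc(OC)cc1 | intermediate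
18 | 1-{4,6-bis(allyloxy)-2-fluoro-3-[(S)-2-(tert-butyldimethylsilyloxy)-3-methylbut-3-enyl]phenyl}-2-(methoxymethoxy)-3-(4-methoxyphenyl)propane-1,3-dione (C2 of the dione not defined) | C=C(C)[C@@H](O[Si](C)(C)C(C)(C)C)Cc1c(OCC=C)cc(OCC=C)c(C(=O)C(OCOC)C(=O)c2ccc(OC)cc2)c1F | intermediate (not isolated)
19 | 5,7-bis(allyloxy)-8-[(S)-2-(tert-butyldimethylsilyloxy)-3-methylbut-3-enyl]-3-(methoxymethoxy)-2-(4-methoxyphenyl)chromen-4-one | C=C(C)[C@@H](O[Si](C)(C)C(C)(C)C)Cc1c(OCC=C)cc(OCC=C)c2c(=O)c(OCOC)c(-c3ccc(OC)cc3)oc12 | intermediate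
20 | 5,7-bis(allyloxy)-8-[(S)-2-(tert-butyldimethylsilyloxy)-3-methylbut-3-enyl]-3-hydroxy-2-(4-methoxyphenyl)chromen-4-one | C=C(C)[C@@H](O[Si](C)(C)C(C)(C)C)Cc1c(OCC=C)cc(OCC=C)c2c(=O)c(O)c(-c3ccc(OC)cc3)oc12 | intermediate (not isolated)
21 | 5,7-bis(allyloxy)-3-hydroxy-8-[(S)-2-hydroxy-3-methylbut-3-enyl]-2-(4-methoxyphenyl)chromen-4-one | C=C(C)[C@@H](O)Cc1c(OCC=C)cc(OCC=C)c2c(=O)c(O)c(-c3ccc(OC)cc3)oc12 | intermediate
22 | 5-(allyloxy)-3,7-dihydroxy-8-[(S)-2-hydroxy-3-methylbut-3-enyl]-2-(4-methoxyphenyl)chromen-4-one | C=C(C)[C@@H](O)Cc1c(O)cc(OCC=C)c2c(=O)c(O)c(-c3ccc(OC)cc3)oc12 | intermediate (not isolated)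
23 | 3,5,7-trihydroxy-8-[(S)-2-hydroxy-3-methylbut-3-enyl]-2-(4-methoxyphenyl)chromen-4-one | C=C(C)[C@@H](O)Cc1c(O)cc(O)c2c(=O)c(O)c(-c3ccc(OC)cc3)oc12 | target

**Count and risks**

Total: 13 steps. Longest linear sequence: 11 steps (1–8, then 11–13); the ketone arm (steps 9 and 10) is two steps.

The three steps most likely to fail:

1. Step 11. What may go wrong is acylation of the enolate at oxygen, or slow acylation by the doubly ortho-substituted, electron-rich aroyl chloride, so that diketonate 18 does not build up. The fallback replaces the acylation by an aldol addition one oxidation level lower and sets out from acid chloride 13. LiAlH(Ot-Bu)3 in THF at −78 °C should reduce it to 4,6-bis(allyloxy)-2-fluoro-3-[(S)-2-(tert-butyldimethylsilyloxy)-3-methylbut-3-enyl]benzaldehyde F1. The lithium enolate of 17 (LDA, THF, −78 °C) can add to an aldehyde only through carbon and should give the aldol adduct 3-{4,6-bis(allyloxy)-2-fluoro-3-[(S)-2-(tert-butyldimethylsilyloxy)-3-methylbut-3-enyl]phenyl}-3-hydroxy-2-(methoxymethoxy)-1-(4-methoxyphenyl)propan-1-one F2 as a diastereomer mixture whose new centres are lost again. Dess–Martin periodinane then leads to diketone 18, and K2CO3 in DMF at 70 °C closes the ring, so the route is rejoined at 19.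

2. Step 6. What may go wrong is entry of the second alkoxide at the shielded fluorine beside the ester, or a third substitution; either removes the fluorine needed for ring closure. The fallback closes the ring before the second ether is made and sets out from ester 9. One equivalent of sodium allyloxide in toluene–THF at −30 °C, where the sodium ion held by the ester carbonyl steers the alkoxide to the open ortho position, should stop at mono-ether 10, which is now isolated. LiOH gives 6-(allyloxy)-2,4-difluoro-3-[(S)-2-(tert-butyldimethylsilyloxy)-3-methylbut-3-enyl]benzoic acid F3, and the chloroenamine of step 8 gives 6-(allyloxy)-2,4-difluoro-3-[(S)-2-(tert-butyldimethylsilyloxy)-3-methylbut-3-enyl]benzoyl chloride F4. Acylation of the enolate of 17 as in step 11 leads through the diketone 1-{6-(allyloxy)-2,4-difluoro-3-[(S)-2-(tert-butyldimethylsilyloxy)-3-methylbut-3-enyl]phenyl}-2-(methoxymethoxy)-3-(4-methoxyphenyl)propane-1,3-dione F5, which can close only onto its one ortho-fluorine, to 5-(allyloxy)-7-fluoro-8-[(S)-2-(tert-butyldimethylsilyloxy)-3-methylbut-3-enyl]-3-(methoxymethoxy)-2-(4-methoxyphenyl)chromen-4-one F6. Its fluorine, para to the C4 carbonyl, is finally displaced by allyl alcohol/NaH in DMF, which rejoins the route at 19. In this order the crowded fluorine is consumed intramolecularly before a second alkoxide is present.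

3. Step 3. What may go wrong is poor facial discrimination, because the two groups on the carbonyl differ little in size, or competing conjugate reduction. The fallback replaces asymmetric reduction by kinetic resolution and sets out from enone 5. Luche reduction (NaBH4, CeCl3·7H2O, MeOH, 0 °C) gives racemic 3-methyl-1-(2,4,6-trifluorophenyl)but-3-en-2-ol F7. Sharpless kinetic resolution (Ti(Oi-Pr)4, D-(−)-diisopropyl tartrate, t-BuOOH, 4 Å sieves, CH2Cl2, −20 °C, run slightly past half conversion) should epoxidise the (R)-enantiomer to (R)-1-[(S)-2-methyloxiran-2-yl]-2-(2,4,6-trifluorophenyl)ethanol F8 and leave the (S)-alcohol, so the route is rejoined at 6.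

**Further compounds**

F1 | step 11 | 4,6-bis(allyloxy)-2-fluoro-3-[(S)-2-(tert-butyldimethylsilyloxy)-3-methylbut-3-enyl]benzaldehyde | C=C(C)[C@@H](O[Si](C)(C)C(C)(C)C)Cc1c(OCC=C)cc(OCC=C)c(C=O)c1F
F2 | step 11 | 3-{4,6-bis(allyloxy)-2-fluoro-3-[(S)-2-(tert-butyldimethylsilyloxy)-3-methylbut-3-enyl]phenyl}-3-hydroxy-2-(methoxymethoxy)-1-(4-methoxyphenyl)propan-1-one (diastereomer mixture at the two new centres) | C=C(C)[C@@H](O[Si](C)(C)C(C)(C)C)Cc1c(OCC=C)cc(OCC=C)c(C(O)C(OCOC)C(=O)c2ccc(OC)cc2)c1F
F3 | step 6 | 6-(allyloxy)-2,4-difluoro-3-[(S)-2-(tert-butyldimethylsilyloxy)-3-methylbut-3-enyl]benzoic acid | C=C(C)[C@@H](O[Si](C)(C)C(C)(C)C)Cc1c(F)cc(OCC=C)c(C(=O)O)c1F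
F4 | step 6 | 6-(allyloxy)-2,4-difluoro-3-[(S)-2-(tert-butyldimethylsilyloxy)-3-methylbut-3-enyl]benzoyl chloride | C=C(C)[C@@H](O[Si](C)(C)C(C)(C)C)Cc1c(F)cc(OCC=C)c(C(=O)Cl)c1F
F5 | step 6 | 1-{6-(allyloxy)-2,4-difluoro-3-[(S)-2-(tert-butyldimethylsilyloxy)-3-methylbut-3-enyl]phenyl}-2-(methoxymethoxy)-3-(4-methoxyphenyl)propane-1,3-dione | C=C(C)[C@@H](O[Si](C)(C)C(C)(C)C)Cc1c(F)cc(OCC=C)c(C(=O)C(OCOC)C(=O)c2ccc(OC)cc2)c1F
F6 | step 6 | 5-(allyloxy)-7-fluoro-8-[(S)-2-(tert-butyldimethylsilyloxy)-3-methylbut-3-enyl]-3-(methoxymethoxy)-2-(4-methoxyphenyl)chromen-4-one | C=C(C)[C@@H](O[Si](C)(C)C(C)(C)C)Cc1c(F)cc(OCC=C)c2c(=O)c(OCOC)c(-c3ccc(OC)cc3)oc12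
F7 | step 3 | rac-3-methyl-1-(2,4,6-trifluorophenyl)but-3-en-2-ol | C=C(C)C(O)Cc1c(F)cc(F)cc1F
F8 | step 3 | (R)-1-[(S)-2-methyloxiran-2-yl]-2-(2,4,6-trifluorophenyl)ethanol | O[C@H](Cc1c(F)cc(F)cc1F)[C@]1(C)CO1
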